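## Analysis of the target

The target is a naamidine-type alkaloid built on a fully substituted imidazole (ring A). N1 carries a methyl group, C2 an exocyclic NH, C4 a secondary carbinol carbon that also bears a 4-methoxyphenyl ring, and C5 a 4-methoxybenzyl group. The exocyclic nitrogen is bonded to C4 of a 1-methylimidazoline-2,5-dione (ring B), the amidine carbon of a dehydrohydantoin whose C=N runs from that carbon to N3. The only stereocentre is the (R)-carbinol carbon; it lies between two aromatic rings with no neighbouring stereo element to relay from, so it must be set by reagent control. The carbinol is doubly benzylic and donor-substituted, so acid ionises it with racemisation or deoxygenation; ring B is an acylamidine/imide that hydroxide, alkoxide and hydrazine open; the 2-aminoimidazole is electron-rich. The difficulty is regiochemical: the N-methyl group must stand next to the benzyl-bearing C5 and away from C4, the two ring carbons carry arylmethyl groups that differ only in oxidation level, and the exocyclic nitrogen must stay free for ring B. The strategy reads the N3–C2–N(exocyclic) amidine of ring A, with the C4 substituent at the ketone level, as N2–C3–N4 of a 3-amino-1,2,4-oxadiazole whose amino nitrogen (the future N1) is the nitrogen of an enaminone. C5 and C4 are then the β- and α-carbons of that enaminone and the carbinol carbon is its carbonyl, so the aryl ketone serves both as the activating group of the ring synthesis and as the handle for asymmetric reduction.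

## Retrosynthetic reasoning

13 ⇒ 12. The C–H bond of the carbinol is cut first, giving ketone 12. Setting the stereocentre in the last step means the ionisable carbinol never meets the acid of the deacylation or the heat of the ring B condensation and needs no protecting group. The forward reaction must deliver hydrogen to one face of an aryl heteroaryl ketone and leave ring B alone.

12 ⇒ 9 + 10. The bond between the exocyclic nitrogen and C4 of ring B is cut, giving aminoimidazole 9 and trione 10. Ring B is the most base-labile part of the molecule, so it is attached after every basic step. The forward reaction is a dehydrative condensation that needs 10 activated at C4 as the silyl imidate 11, so that the nitrogen ends on the carbonyl carbon next to N3 and not on the one next to the N-methyl group.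

9 ⇒ 8 ⇒ 7. Two functional-group operations are removed: the N-acetyl group is put back (9 ⇒ 8) and the N1–CH3 bond is cut (8 ⇒ 7). The acetyl group comes free of charge from the ring synthesis and shields the exocyclic nitrogen during alkylation. The forward alkylation must choose N1 over N3; the anion of a 4-acylimidazole reacts at the nitrogen remote from the acyl group, which here is N1.

7 ⇒ 5 (key disconnection). The N3–C4 bond of ring A is opened and an O–N bond is reinstated between the acetyl oxygen and N3, turning the imidazole into the oxadiazolyl enaminone 5. This removes the whole heterocycle-forming problem in one isomerisation: 5 and 7 have the same formula, the aroyl group is placed at C4 by the mechanism, and the benzyl group at C5 follows from the constitution of 5. The forward step must make the enaminone α-carbon attack the oxadiazole N2; it passes through the 4H-imidazole 6.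

5 ⇒ 3 + 4. The enamine C–N bond is cut to give diketone 3 and aminooxadiazole 4. The forward condensation has to take place at the benzyl ketone of 3, not at the anisoyl carbonyl; this is the one point where the regiochemistry of ring A is decided, and it can be checked on 5 before the key step.

3 ⇒ 1 + 2. The C2–C3 bond of the diketone is cut to give ketone 1 and ester 2, a crossed Claisen condensation between two inexpensive anisole derivatives.

## Alternatives that were turned down

Alternative 1: Ring A is closed from an acyclic N-propargyl guanidine A2, built from methyl (R)-4-methoxymandelate A1, and 4-methoxyphenyl triflate A3. With Pd(OAc)2, RuPhos and LiOtBu the arylpalladium species and the N-methyl nitrogen add across the alkyne, forming N1–C5 and the bond from the former terminal carbon to the aryl ring; a proton shift then aromatises the benzylidene imidazoline to the sulfonamide A4.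
- For it: the N-methyl position is fixed by construction, the stereocentre is bought and not made, and the benzyl aryl group is introduced convergently. On these points it is stronger than the chosen route.
- Against it: A2 needs many steps from A1 and passes through an α-aryl-α-silyloxy aldehyde that epimerises readily. The aromatising proton shift goes through an aza-allyl anion with a β-silyloxy group, so E1cB loss of the oxygen substituent threatens the very carbinol the route is meant to preserve. Two protecting groups must then be removed before and after ring B is attached.
- Comparison: the chosen route has no stereocentre until the last step, uses achiral bulk starting materials and is several steps shorter.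

Alternative 2: Both C–N bonds of ring A are made at once from N-methylpyrimidin-2-amine A5 and 2-bromo-1,4-bis(4-methoxyphenyl)butane-1,3-dione A6. The pyrimidine ring nitrogen is alkylated (N3–C4), the methylamino group condenses with the benzyl ketone (N1–C5), and the imidazo[1,2-a]pyrimidinium bromide A7 results; hydrazinolysis of the pyrimidine ring would then release compound 9 of the chosen route.
- For it: it reaches 9 one step sooner, needs no N-methylation and no protecting group. On step economy and N-methyl placement it is the stronger plan.
- Against it: A6 is a positive-halogen donor at a hindered, largely enolised carbon, so bromine transfer to the aminopyrimidine and reduction back to 3 compete with substitution. A secondary amine must condense with one ketone of a 2-amino-1,3-dicarbonyl that is prone to acyl cleavage, and the hydrazinolysis has to spare an aryl ketone.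
- Comparison: the regiochemistry rests on the same ketone-electrophilicity argument as in the chosen route, but there the choice is made in a reversible, checkable condensation giving a stable enaminone. In the ring closure that follows, the acyl group is required by the mechanism and is not exposed to attack.

Alternative 3: No ring is formed; the ketone is assembled on a preformed core derived from creatinine A8. Pd(OAc)2 with di(1-adamantyl)-n-butylphosphine joins the imidazol-4-yl bromide A9, carbon monoxide A10 and 4-methoxyphenylboronic acid A11 to give the formamidine-protected ketone A12, forming both bonds to the carbonyl carbon.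
- For it: the N-methyl and 2-amino positions are inherited from A8, and the aryl ketone is introduced late and modularly. On these two points it is stronger.
- Against it: A9 needs several steps from A8, including conversion of a lactam carbonyl into an aromatic bromide. Oxidative addition into an electron-rich, ortho-substituted aminoimidazolyl bromide is slow, and direct biaryl coupling without carbonyl insertion competes. The formamidine must be removed, and A10 is a toxic gas.
- Comparison: the chosen route makes the aryl ketone in the first step by a Claisen condensation, uses no palladium, and is shorter.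

Key step: step 3

Assumption: 2-acylamino- and 2-aminoimidazoles and ring B are drawn as the amino tautomers of the target SMILES, and 1, 2, 4 and 10 are taken as purchasable.

## Route

Step 1
Reactants: 1 4'-methoxyacetophenone; 2 methyl 4-methoxyphenylacetate
Product: 3 1,4-bis(4-methoxyphenyl)butane-1,3-dione
Conditions: NaH (2.5 equiv), THF, 0 °C to reflux; then aq. HCl
Reagents that add atoms: none
Why: Crossed Claisen condensation: the sodium enolate of 1 is acylated by ester 2 and the equilibrium is pulled through by irreversible deprotonation of the 1,3-diketone. Self-condensation of 2 is the expected by-product and the acidic diketone can be separated from it by base extraction.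

Step 2
Reactants: 3 1,4-bis(4-methoxyphenyl)butane-1,3-dione; 4 5-methyl-1,2,4-oxadiazol-3-amine
Product: 5 (Z)-1,4-bis(4-methoxyphenyl)-3-[(5-methyl-1,2,4-oxadiazol-3-yl)amino]but-2-en-1-one
Conditions: TsOH·H2O (cat.), toluene, reflux, Dean–Stark
Reagents that add atoms: none
Why: Acid-catalysed enaminone formation from a 3-amino-1,2,4-oxadiazole and a 1,3-diketone, a known reaction of this amine. The benzyl ketone is the more electrophilic carbonyl because the anisoyl carbonyl is deactivated by the p-methoxyphenyl ring, and the product is held as the conjugated Z-enaminone by its N–H···O=C hydrogen bond while water is removed.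

Step 3
Reactants: 5 (Z)-1,4-bis(4-methoxyphenyl)-3-[(5-methyl-1,2,4-oxadiazol-3-yl)amino]but-2-en-1-one
Product: 7 N-[4-(4-methoxybenzoyl)-5-(4-methoxybenzyl)-1H-imidazol-2-yl]acetamide, via 4H-imidazole tautomer 6 (not isolated)
Conditions: NaOEt (1.2 equiv), EtOH, reflux; then AcOH
Reagents that add atoms: none
Why: Ethoxide removes the enaminone N–H to give a delocalised aza-enolate whose carbon terminus, the carbon α to the anisoyl group, can reach ring N2 once the side chain turns syn to it. That carbon attacks N2 in the ring plane, into the σ* orbital of the weak O1–N2 bond, so the N3–C4 bond of the imidazole forms as O1 leaves and the old C5–O1 unit with its methyl group becomes the acetyl group on the former N4; this is the Boulton–Katritzky rearrangement, known for N-(1,2,4-oxadiazol-3-yl) enaminoketones, which give 2-acylamino-4-acylimidazoles. The closure is a 5-exo displacement at nitrogen, the leaving oxygen lying outside the new ring N2–C3–N–C=C, through a planar bicyclic transition state. The first product 6 has an acidic C4–H between the new C=N and the ketone, and its loss gives the aromatic imidazolide of 7, which together with amide formation makes the step irreversible. No stereocentre persists, since the C4 centre of 6 is transient and racemic. The step needs closure through the carbon α to the ketone and not through the benzylic carbon: the conjugated anion places its carbanion character on the α-carbon, and the benzylic carbon could only react after a deconjugating proton shift. Attack through nitrogen or oxygen would give three- or seven-membered rings and should not compete. The aroyl group therefore ends at C4 and the benzyl group at C5 as a direct consequence of the constitution of 5.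

Step 4
Reactants: 7 N-[4-(4-methoxybenzoyl)-5-(4-methoxybenzyl)-1H-imidazol-2-yl]acetamide
Product: 8 N-[4-(4-methoxybenzoyl)-5-(4-methoxybenzyl)-1-methyl-1H-imidazol-2-yl]acetamide
Conditions: MeI (1.05 equiv), K2CO3, DMF, 0 °C to rt
Reagents that add atoms: iodomethane, CI
Why: SN2 N-alkylation of the imidazolide anion: a 4-acylimidazolide alkylates at the nitrogen remote from the acyl group, here N1 next to the benzyl carbon, which is also the less hindered nitrogen and gives the conjugated vinylogous amide. One equivalent of MeI limits alkylation of the acetamide nitrogen and double alkylation.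

Step 5
Reactants: 8 N-[4-(4-methoxybenzoyl)-5-(4-methoxybenzyl)-1-methyl-1H-imidazol-2-yl]acetamide
Product: 9 [2-amino-5-(4-methoxybenzyl)-1-methyl-1H-imidazol-4-yl](4-methoxyphenyl)methanone
Conditions: 6 M HCl, EtOH, reflux; then aq. NaHCO3
Reagents that add atoms: none
Why: Acid hydrolysis of a heteroaryl acetamide. The aryl methyl ethers, the ketone and the N-methylimidazole are stable to aqueous HCl, and the aminoimidazole is protected as its salt until neutralisation.

Step 6
Reactants: 9 [2-amino-5-(4-methoxybenzyl)-1-methyl-1H-imidazol-4-yl](4-methoxyphenyl)methanone; 10 1-methylparabanic acid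
Product: 12 4-{[4-(4-methoxybenzoyl)-5-(4-methoxybenzyl)-1-methyl-1H-imidazol-2-yl]amino}-1-methyl-1H-imidazole-2,5-dione, via silyl imidate 11 (not isolated)
Conditions: 10, N,O-bis(trimethylsilyl)acetamide, MeCN, 80 °C; then 9, toluene, 110 °C; MeOH work-up
Reagents that add atoms: none
Why: Condensation of a 2-aminoimidazole with silyl-activated 1-methylparabanic acid, the established way to attach ring B of the naamidines. Silylation of the imide gives the O-silyl imidate 11, whose C4, flanked by C5=O, is the most electrophilic carbon, and addition–elimination by the amino group of 9 puts the nitrogen on the carbon next to N3. The neutral, non-aqueous conditions spare ring B and the ketone.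

Step 7
Reactants: 12 4-{[4-(4-methoxybenzoyl)-5-(4-methoxybenzyl)-1-methyl-1H-imidazol-2-yl]amino}-1-methyl-1H-imidazole-2,5-dione
Product: 13 4-({4-[(R)-hydroxy(4-methoxyphenyl)methyl]-5-(4-methoxybenzyl)-1-methyl-1H-imidazol-2-yl}amino)-1-methyl-1H-imidazole-2,5-dione
Conditions: RuCl(p-cymene)(TsDPEN) (5 mol %, enantiomer chosen for the R configuration of 13), HCO2H/Et3N (1:1), DMF, 40 °C
Reagents that add atoms: none
Why: Noyori asymmetric transfer hydrogenation of an aryl heteroaryl ketone, selective for the ketone over the acylamidine and imide carbonyls of ring B. The unhindered p-anisyl ring can lie coplanar with the carbonyl and take the CH/π contact with the η6-arene, while the imidazolyl flank with its C5 benzyl group acts as the encumbered substituent, as in ortho-substituted benzophenones; on this model the catalyst should distinguish the two faces of the ketone, with the chosen enantiomer leading to the (R)-carbinol. The sense is to be confirmed by Mosher ester analysis, and the near-neutral formate buffer avoids acid ionisation of the product.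

## Compound list

1 | 4'-methoxyacetophenone | COc1ccc(C(C)=O)cc1 | starting material
2 | methyl 4-methoxyphenylacetate | COC(=O)Cc1ccc(OC)cc1 | starting material
3 | 1,4-bis(4-methoxyphenyl)butane-1,3-dione | COc1ccc(CC(=O)CC(=O)c2ccc(OC)cc2)cc1 | intermediate
4 | 5-methyl-1,2,4-oxadiazol-3-amine | Cc1nc(N)no1 | starting material
5 | (Z)-1,4-bis(4-methoxyphenyl)-3-[(5-methyl-1,2,4-oxadiazol-3-yl)amino]but-2-en-1-one | Cc1nc(N/C(Cc2ccc(OC)cc2)=C\C(=O)c2ccc(OC)cc2)no1 | intermediate
6 | N-[4-(4-methoxybenzoyl)-5-(4-methoxybenzyl)-4H-imidazol-2-yl]acetamide (racemic at C4, formed in the flask, not isolated) | CC(=O)NC1=NC(C(=O)c2ccc(OC)cc2)C(Cc2ccc(OC)cc2)=N1 | intermediate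
7 | N-[4-(4-methoxybenzoyl)-5-(4-methoxybenzyl)-1H-imidazol-2-yl]acetamide | CC(=O)Nc1nc(C(=O)c2ccc(OC)cc2)c(Cc2ccc(OC)cc2)[nH]1 | intermediate
8 | N-[4-(4-methoxybenzoyl)-5-(4-methoxybenzyl)-1-methyl-1H-imidazol-2-yl]acetamide | CC(=O)Nc1nc(C(=O)c2ccc(OC)cc2)c(Cc2ccc(OC)cc2)n1C | intermediate
9 | [2-amino-5-(4-methoxybenzyl)-1-methyl-1H-imidazol-4-yl](4-methoxyphenyl)methanone | Cn1c(N)nc(C(=O)c2ccc(OC)cc2)c1Cc1ccc(OC)cc1 | intermediate
10 | 1-methylparabanic acid (1-methylimidazolidine-2,4,5-trione) | CN1C(=O)NC(=O)C1=O | starting material
11 | 1-methyl-4-(trimethylsilyloxy)-1H-imidazole-2,5-dione (formed in the flask, not isolated) | CN1C(=O)N=C(O[Si](C)(C)C)C1=O | intermediate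
12 | 4-{[4-(4-methoxybenzoyl)-5-(4-methoxybenzyl)-1-methyl-1H-imidazol-2-yl]amino}-1-methyl-1H-imidazole-2,5-dione | COc1ccc(Cc2c(C(=O)c3ccc(OC)cc3)nc(NC3=NC(=O)N(C)C3=O)n2C)cc1 | intermediate
13 | 4-({4-[(R)-hydroxy(4-methoxyphenyl)methyl]-5-(4-methoxybenzyl)-1-methyl-1H-imidazol-2-yl}amino)-1-methyl-1H-imidazole-2,5-dione | COc1ccc(Cc2c([C@H](O)c3ccc(OC)cc3)nc(NC3=NC(=O)N(C)C3=O)n2C)cc1 | target

## Step count and least certain steps

Total step count: 7. Longest linear sequence: 7 steps (1 and 2 to 13); 4 and 10 enter as purchased building blocks.

Step 3 (key step). The most likely failures are ethoxide-induced cleavage of the substrate in place of rearrangement (attack at the oxadiazole C5 or retro-Claisen-type deacylation of the enaminone) and partial ring closure through the benzylic carbon after a proton shift in the anion, which would give a constitutional isomer. Fallback: setting out from 3, bromination at C2 with N-bromosuccinimide gives 2-bromo-1,4-bis(4-methoxyphenyl)butane-1,3-dione F1. Condensation of F1 with N-acetylguanidine in DMF (alkylation of a guanidine nitrogen at C2, then cyclodehydration onto the more electrophilic benzyl ketone) gives 7, where the route is rejoined before step 4.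

Step 4. Alkylation may go to the wrong nitrogen (N3 or the acetamide nitrogen) or proceed twice, because three nitrogen atoms share the charge of the anion. Fallback: setting out from 3, the bromodiketone F1 is made as above and heated with N-methylpyrimidin-2-amine in MeCN. Alkylation of the pyrimidine ring nitrogen and cyclodehydration of the methylamino group onto the benzyl ketone give 3-(4-methoxybenzoyl)-2-(4-methoxybenzyl)-1-methylimidazo[1,2-a]pyrimidin-1-ium bromide F2, in which the methyl group is placed by construction. Hydrazine hydrate in EtOH then cleaves the pyrimidine ring and releases 9, where the route is rejoined before step 6.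

Step 7. Three things may go wrong:
- slow hydride transfer to a ketone that is a vinylogous amide;
- poor facial discrimination between two aryl-type flanks;
- ionisation of the product carbinol in the formate medium, leading to racemisation or over-reduction.

Fallback: the stereocentre is set before ring B is present. Setting out from 8, Corey–Bakshi–Shibata reduction with (S)-2-methyl-CBS-oxazaborolidine and BH3·SMe2 in THF, with the encumbered imidazolyl as the large group, gives N-{4-[(R)-hydroxy(4-methoxyphenyl)methyl]-5-(4-methoxybenzyl)-1-methyl-1H-imidazol-2-yl}acetamide F3. The sequence then continues: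
- TBSCl and imidazole in DMF give the silyl ether N-{4-[(R)-(tert-butyldimethylsilyloxy)(4-methoxyphenyl)methyl]-5-(4-methoxybenzyl)-1-methyl-1H-imidazol-2-yl}acetamide F4.
- Hydrazine hydrate in EtOH removes the acetyl group without acid and gives 4-[(R)-(tert-butyldimethylsilyloxy)(4-methoxyphenyl)methyl]-5-(4-methoxybenzyl)-1-methyl-1H-imidazol-2-amine F5.
- Condensation with 10 under the conditions of step 6 gives the silyl ether of the target, 4-({4-[(R)-(tert-butyldimethylsilyloxy)(4-methoxyphenyl)methyl]-5-(4-methoxybenzyl)-1-methyl-1H-imidazol-2-yl}amino)-1-methyl-1H-imidazole-2,5-dione F6.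
- Bu4NF buffered with AcOH in THF removes the silyl group and gives 13.

Step 2. The weakly nucleophilic amine may condense slowly, or in part at the anisoyl carbonyl, which would carry the wrong constitution into the key step. Fallback: setting out from 4, the carbon chain is built as an ynone so that nitrogen can only enter at the benzyl-bearing carbon. 4-Methoxybenzoyl chloride and 3-(4-methoxyphenyl)prop-1-yne are coupled with PdCl2(PPh3)2, CuI and Et3N in THF to give 1,4-bis(4-methoxyphenyl)but-2-yn-1-one F7. Base-promoted conjugate addition of 4 (Cs2CO3, MeCN) to the β-carbon of F7, or of its allenyl ketone isomer, gives 5, where the route is rejoined before step 3.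

## Further compounds

F1 | step 3 | 2-bromo-1,4-bis(4-methoxyphenyl)butane-1,3-dione | COc1ccc(CC(=O)C(Br)C(=O)c2ccc(OC)cc2)cc1
F2 | step 4 | 3-(4-methoxybenzoyl)-2-(4-methoxybenzyl)-1-methylimidazo[1,2-a]pyrimidin-1-ium bromide | C[N+]1=C2N=CC=CN2C(C(=O)c2ccc(OC)cc2)=C1Cc1ccc(OC)cc1.[Br-]
F3 | step 7 | N-{4-[(R)-hydroxy(4-methoxyphenyl)methyl]-5-(4-methoxybenzyl)-1-methyl-1H-imidazol-2-yl}acetamide | CC(=O)Nc1nc([C@H](O)c2ccc(OC)cc2)c(Cc2ccc(OC)cc2)n1C
F4 | step 7 | N-{4-[(R)-(tert-butyldimethylsilyloxy)(4-methoxyphenyl)methyl]-5-(4-methoxybenzyl)-1-methyl-1H-imidazol-2-yl}acetamide | CC(=O)Nc1nc([C@H](O[Si](C)(C)C(C)(C)C)c2ccc(OC)cc2)c(Cc2ccc(OC)cc2)n1C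
F5 | step 7 | 4-[(R)-(tert-butyldimethylsilyloxy)(4-methoxyphenyl)methyl]-5-(4-methoxybenzyl)-1-methyl-1H-imidazol-2-amine | Cn1c(N)nc([C@H](O[Si](C)(C)C(C)(C)C)c2ccc(OC)cc2)c1Cc1ccc(OC)cc1
F6 | step 7 | 4-({4-[(R)-(tert-butyldimethylsilyloxy)(4-methoxyphenyl)methyl]-5-(4-methoxybenzyl)-1-methyl-1H-imidazol-2-yl}amino)-1-methyl-1H-imidazole-2,5-dione | COc1ccc(Cc2c([C@H](O[Si](C)(C)C(C)(C)C)c3ccc(OC)cc3)nc(NC3=NC(=O)N(C)C3=O)n2C)cc1
F7 | step 2 | 1,4-bis(4-methoxyphenyl)but-2-yn-1-one | COc1ccc(CC#CC(=O)c2ccc(OC)cc2)cc1
A1 | alternative 1 | methyl (R)-2-hydroxy-2-(4-methoxyphenyl)acetate (methyl (R)-4-methoxymandelate) | COC(=O)[C@H](O)c1ccc(OC)cc1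
A2 | alternative 1 | N-[(1R)-1-(tert-butyldimethylsilyloxy)-1-(4-methoxyphenyl)but-3-yn-2-yl]-N'-methyl-N''-[2-(trimethylsilyl)ethanesulfonyl]guanidine (either configuration at C2 of the butynyl chain) | C#CC(NC(NC)=NS(=O)(=O)CC[Si](C)(C)C)[C@H](O[Si](C)(C)C(C)(C)C)c1ccc(OC)cc1
A3 | alternative 1 | 4-methoxyphenyl trifluoromethanesulfonate | COc1ccc(OS(=O)(=O)C(F)(F)F)cc1
A4 | alternative 1 | N-{4-[(R)-(tert-butyldimethylsilyloxy)(4-methoxyphenyl)methyl]-5-(4-methoxybenzyl)-1-methyl-1H-imidazol-2-yl}-2-(trimethylsilyl)ethanesulfonamide | C[Si](C)(C)CCS(=O)(=O)Nc1nc([C@H](O[Si](C)(C)C(C)(C)C)c2ccc(OC)cc2)c(Cc2ccc(OC)cc2)n1C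
A5 | alternative 2 | N-methylpyrimidin-2-amine | CNc1ncccn1
A6 | alternative 2 | 2-bromo-1,4-bis(4-methoxyphenyl)butane-1,3-dione | COc1ccc(CC(=O)C(Br)C(=O)c2ccc(OC)cc2)cc1
A7 | alternative 2 | 3-(4-methoxybenzoyl)-2-(4-methoxybenzyl)-1-methylimidazo[1,2-a]pyrimidin-1-ium bromide | C[N+]1=C2N=CC=CN2C(C(=O)c2ccc(OC)cc2)=C1Cc1ccc(OC)cc1.[Br-]
A8 | alternative 3 | creatinine (2-amino-1-methyl-1,5-dihydro-4H-imidazol-4-one) | CN1CC(=O)N=C1N
A9 | alternative 3 | (E)-N'-[4-bromo-5-(4-methoxybenzyl)-1-methyl-1H-imidazol-2-yl]-N,N-dimethylformimidamide | CN(C)/C=N/c1nc(Br)c(Cc2ccc(OC)cc2)n1C
A10 | alternative 3 | carbon monoxide | [C-]#[O+]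
A11 | alternative 3 | 4-methoxyphenylboronic acid | COc1ccc(B(O)O)cc1
A12 | alternative 3 | (E)-N'-[4-(4-methoxybenzoyl)-5-(4-methoxybenzyl)-1-methyl-1H-imidazol-2-yl]-N,N-dimethylformimidamide | CN(C)/C=N/c1nc(C(=O)c2ccc(OC)cc2)c(Cc2ccc(OC)cc2)n1C
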